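**Plan**
- Retrosynthetic cuts, in order: the C15 acid, C16 acetate and C17 hydroxyl go back to a butenolide and then to a 3-substituted furan; the C9–C11 bond is cut (2-(furan-3-yl)ethyl nucleophile on a C9 ketone); ring A is opened at C3–C4 (radical conjugate cyclisation); C1–C10 and C10–C20 are cut (aldol and methylation of a carvone enolate).
- Enabling feature: ring B (C5–C10), with the C5 stereocentre, the C7=C8 alkene that carries C17 and an oxygen on C9, is the ring of carvone, and the isopropenyl group on C5 is C4 with its two methyls C18 and C19.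
- Forward order: ring B is bought; C10 is made quaternary (C20, then C1–C3 as an acryloyl group); ring A is closed; the C1 oxygen is removed; the C11–C16 chain is attached at C9 as a furan and the C7=C8 alkene is restored; the furan becomes the Z-acetoxy acid, with C17 hydroxylated late.
- Stereochemistry: C5 from (S)-carvone; C10 from aldol addition anti to the isopropenyl group; C9 from axial protonation in the Li/NH3 reduction; the Z alkene from the butenolide ring.

Key step: step 4

Remark: atoms carry labdane numbers (C17 on C8, C18/C19 on C4, C20 on C10). The target is an ent-labdane, (5R,9S,10R), with C20 and the C9 chain cis and H5 anti to C20. Compounds 4 and 7 are carried as epimer mixtures at a centre that is erased in the following step, and the C9 carbinol configuration of 18 is of no consequence.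

**Step 1**
Reactants: 1 (S)-(+)-carvone; 2 iodomethane
Product: 4 6-methylcarvone, via lithium dienolate of carvone 3 (not isolated)
Conditions: LiN(i-Pr)2 (LDA, 1.05 equiv), THF, −78 °C; MeI, −78 → 0 °C
Reagents that add atoms: none
Why: Kinetic α′-deprotonation of the enone and SN2 methylation of the cross-conjugated dienolate is a standard enolate alkylation, and the C6 configuration need not be controlled because this centre is planarised again in step 2.

**Step 2**
Reactants: 4 6-methylcarvone; 5 acrolein
Product: 7 aldol adduct 6-(1-hydroxyprop-2-en-1-yl)-6-methylcarvone, via lithium enolate of 6-methylcarvone 6 (not isolated)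
Conditions: LiN(i-Pr)2 (1.1 equiv), THF, −78 °C; acrolein, −78 °C, 15 min; AcOH/THF quench at −78 °C
Reagents that add atoms: none
Why: A kinetic lithium-enolate aldol addition (1,2-addition to the enal) forms C1–C10, and the aldehyde should approach the tetrasubstituted enolate anti to the neighbouring isopropenyl group, which sets the quaternary C10 with its methyl cis and the new chain trans to the isopropenyl group; the carbinol epimers converge in step 3.

**Step 3**
Reactants: 7 aldol adduct
Product: 8 6-acryloyl-6-methylcarvone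
Conditions: Dess–Martin periodinane, CH2Cl2, 0 °C → rt
Reagents that add atoms: none
Why: Dess–Martin oxidation of the secondary allylic alcohol runs under near-neutral conditions that avoid retro-aldol cleavage at the non-enolisable quaternary C10.

**Step 4**
Reactants: 8 6-acryloyl-6-methylcarvone
Product: 9 trans-fused bicyclic 7-ene-1,9-dione
Conditions: Fe(acac)3 (0.3 equiv), PhSiH3 (2.5 equiv), EtOH/ethylene glycol (5:1), 0.02 M, 60 °C, Ar
Reagents that add atoms: none
Why: An iron hydride formed from Fe(acac)3 and PhSiH3 transfers a hydrogen atom to the CH2 terminus of the electron-rich isopropenyl group, which gives the tertiary C4 radical with both methyls in place; this nucleophilic radical adds to the terminal carbon C3 of the acryloyl group, and the α-keto radical at C2 is reduced by divalent iron to the enolate and protonated by ethanol. The closest known reaction type is the Fe(acac)3/PhSiH3 reductive olefin coupling, used here as an intramolecular Giese-type radical conjugate addition. Ring A closes in the 6-endo-trig mode through C4–C5–C10–C1–C2–C3, since the 5-exo alternative would bond to the α-carbon and leave an unstabilised primary radical. No stereocentre is created (C4 becomes the gem-dimethyl carbon, C2 a methylene), and the trans ring fusion follows from the trans relation of the acryloyl and isopropenyl groups on C10 and C5, which can bridge only diequatorially. The step needs hydrogen-atom transfer to the 1,1-disubstituted alkene instead of either enone and endo instead of exo closure, and both follow from alkene polarity: the hydride reacts fastest with the electron-rich alkene, and the tertiary radical attacks the unsubstituted β-terminus of the vinyl ketone.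

**Step 5**
Reactants: 9 bicyclic 7-ene-1,9-dione
Product: 11 C1 enol triflate of the enedione, via potassium C1 enolate 10 (not isolated)
Conditions: KN(SiMe3)2 (KHMDS, 1.1 equiv), THF, −78 °C; PhNTf2, −78 → 0 °C; aq NH4Cl
Reagents that add atoms: N-phenylbis(trifluoromethanesulfonimide), O=S(=O)(N(c1ccccc1)S(=O)(=O)C(F)(F)F)C(F)(F)F
Why: The C1 ketone has α-hydrogens only at C2 and the C9 enone has no α′-hydrogen, so kinetic deprotonation and O-sulfonylation (enol triflate formation) should occur regioselectively at C1–C2.

**Step 6**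
Reactants: 11 C1 enol triflate
Product: 12 bicyclic 1,7-dien-9-one
Conditions: Pd(OAc)2 (5 mol %), PPh3 (10 mol %), HCO2H (2 equiv), Bu3N (3 equiv), DMF, 60 °C
Reagents that add atoms: none
Why: Palladium-catalysed formate reduction of an enol triflate (oxidative addition to zerovalent palladium, formate exchange, decarboxylation, reductive elimination) replaces C–O by C–H without touching the enone.

**Step 7**
Reactants: 12 bicyclic 1,7-dien-9-one
Product: 13 bicyclic 7-en-9-one
Conditions: H2 (1–3 atm), RhCl(PPh3)3 (5 mol %), benzene/EtOH (1:1), rt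
Reagents that add atoms: none
Why: Homogeneous hydrogenation over RhCl(PPh3)3 saturates the cis-disubstituted C1=C2 alkene and spares the trisubstituted conjugated C7=C8 alkene (the selectivity known from carvone to carvotanacetone), which completes the removal of the C1 oxygen.

**Step 8**
Reactants: 14 2-(furan-3-yl)ethanol
Product: 15 3-(2-iodoethyl)furan
Conditions: PPh3, imidazole, iodine, CH2Cl2, 0 °C → rt
Reagents that add atoms: iodine, [I][I]
Why: Appel-type iodination converts the primary alcohol into the iodide by SN2 displacement of the alkoxyphosphonium intermediate.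

**Step 9**
Reactants: 15 3-(2-iodoethyl)furan; 13 bicyclic 7-en-9-one
Product: 18 C9 tertiary allylic alcohol, via 2-(furan-3-yl)ethyllithium 16 (not isolated), via dichloro[2-(furan-3-yl)ethyl]cerium 17 (not isolated)
Conditions: 15 (2 equiv), t-BuLi (4 equiv), Et2O, −78 °C; CeCl3 (anhydrous, 2.2 equiv), THF, −78 °C; 13, −78 → −20 °C; aq NH4Cl
Reagents that add atoms: none
Why: Iodine–lithium exchange gives the primary alkyllithium, and transmetalation to the weakly basic, oxophilic organocerium reagent should give clean 1,2-addition to the hindered C9 enone, with attack anti to the axial C20 methyl expected but irrelevant because the carbinol centre is destroyed in step 10.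

**Step 10**
Reactants: 18 C9 tertiary allylic alcohol
Product: 19 transposed 8-en-7-one
Conditions: pyridinium chlorochromate (C5H5NH)[CrO3Cl] (3 equiv), 4 Å MS, CH2Cl2, rt
Reagents that add atoms: pyridinium chlorochromate, [O-][Cr](=O)(=O)Cl.c1cc[nH+]cc1
Why: In the Babler–Dauben oxidative transposition the tertiary allylic chromate ester undergoes a [3,3] shift to C7 and the secondary chromate is oxidised, which moves the oxygen from C9 to C7 and the alkene to C8=C9.

**Step 11**
Reactants: 19 transposed 8-en-7-one
Product: 21 C7 enol triflate, via lithium C7 enolate 20 (not isolated)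
Conditions: Li (2.2 equiv), t-BuOH (1.0 equiv), NH3(l)/THF, −78 °C; NH3 evaporated; PhNTf2, THF, −78 → 0 °C; aq NH4Cl
Reagents that add atoms: N-phenylbis(trifluoromethanesulfonimide), O=S(=O)(N(c1ccccc1)S(=O)(=O)C(F)(F)F)C(F)(F)F
Why: Dissolving-metal (Birch-type) reduction of the tetrasubstituted enone protonates the β-carbon C9 axially, anti to the axial C20 methyl, so the side chain becomes equatorial and cis to C20 as in the target, and the regiodefined lithium enolate is trapped on oxygen as the C7–C8 enol triflate.

**Step 12**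
Reactants: 21 C7 enol triflate
Product: 22 furanolabdadiene 15,16-epoxy-ent-labda-7,13(16),14-triene
Conditions: Pd(OAc)2 (5 mol %), PPh3 (10 mol %), HCO2H (2 equiv), Bu3N (3 equiv), DMF, 60 °C
Reagents that add atoms: none
Why: The same palladium-catalysed formate reduction as in step 6 removes the triflate and leaves the C7=C8 alkene in its final position with C17 as a methyl group, the furan being inert.

**Step 13**
Reactants: 22 furanolabdadiene
Product: 24 γ-hydroxybutenolide 16-hydroxy-ent-labda-7,13-dien-15,16-olide, via furan endoperoxide 23 (not isolated)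
Conditions: O2, hν (visible), tetraphenylporphyrin (cat.), i-Pr2NEt, CH2Cl2, −78 °C → rt
Reagents that add atoms: oxygen, O=O
Why: Sensitised singlet oxygen adds [4+2] to the furan much faster than it undergoes the ene reaction with the C7=C8 alkene at −78 °C, and the hindered amine removes the less encumbered bridgehead hydrogen on C15 (Kornblum–DeLaMare-type fragmentation), so C15 becomes the lactone carbonyl and C16 the hemiacetal carbon.

**Step 14**
Reactants: 24 γ-hydroxybutenolide
Product: 26 butenolide ent-labda-7,13-dien-15,16-olide, via sodium hydroxy carboxylate 25 (not isolated)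
Conditions: NaBH4, EtOH, 0 °C; then 1 M HCl to pH 2, rt
Reagents that add atoms: none
Why: Borohydride reduces the open-chain aldehyde tautomer of the γ-hydroxybutenolide and acidification closes the Z-hydroxy acid to the lactone (standard reduction–lactonisation), the ring fixing the Z geometry of C13=C14.

**Step 15**
Reactants: 26 butenolide
Product: 29 SEM ester of 16-acetoxy-ent-labda-7,13Z-dien-15-oic acid, via potassium hydroxy carboxylate 27 (not isolated), via hydroxy SEM ester 28 (not isolated)
Conditions: KOH (1.0 equiv), THF/H2O, rt; concentrate, toluene azeotrope; SEMCl (1.05 equiv), DMF, 0 °C; then Ac2O, pyridine, DMAP (cat.), 0 °C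
Reagents that add atoms: potassium hydroxide, [K+].[OH-]; 2-(trimethylsilyl)ethoxymethyl chloride, C[Si](C)(C)CCOCCl; acetic anhydride, CC(=O)OC(C)=O
Why: Saponification opens the lactone to the Z-hydroxy carboxylate, the carboxylate is alkylated by the reactive chloromethyl ether faster than the neutral hydroxyl, and immediate DMAP-catalysed acetylation should cap the primary alcohol before it can relactonise, the alkene geometry being retained from the ring.

**Step 16**
Reactants: 29 acetoxy SEM ester
Product: 30 17-hydroxy acetoxy SEM ester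
Conditions: SeO2 (0.5 equiv), t-BuOOH (3 equiv), CH2Cl2, 0 °C → rt
Reagents that add atoms: tert-butyl hydroperoxide, CC(C)(C)OO; selenium dioxide, O=[Se]=O
Why: Riley allylic oxidation in its catalytic form (ene reaction, then [2,3]-sigmatropic shift) should attack only the electron-rich C7=C8 alkene and hydroxylate the methyl group on its more substituted end (C17), the site that reacts in drim-7-enes and labd-7-enes.

**Step 17**
Reactants: 30 17-hydroxy acetoxy SEM ester
Product: 31 16-acetoxy-17-hydroxy-ent-labda-7,13Z-dien-15-oic acid (target)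
Conditions: MgBr2·OEt2 (4 equiv), Et2O, rt; pH 4 aqueous work-up
Reagents that add atoms: none
Why: MgBr2 chelates the acyl acetal and cleaves the SEM ester by bromide attack at the O–CH2–O carbon (known for alkoxymethyl esters) under conditions that should leave the allylic acetate, the allylic alcohol and both alkenes untouched.

**Compound list**
1 | (S)-(+)-carvone, (5S)-2-methyl-5-(prop-1-en-2-yl)cyclohex-2-en-1-one | CC(=C)[C@H]1CC=C(C)C(=O)C1 | starting material
2 | iodomethane | CI | starting material
3 | lithium dienolate of carvone (deprotonated at C6, carvone numbering) | CC(=C)[C@H]1CC=C(C)C([O-])=C1.[Li+] | intermediate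
4 | 6-methylcarvone, (5S)-2,6-dimethyl-5-(prop-1-en-2-yl)cyclohex-2-en-1-one, both C6 epimers (trans expected to predominate) | CC(=C)[C@H]1CC=C(C)C(=O)C1C | intermediate
5 | acrolein | C=CC=O | starting material
6 | lithium enolate of 6-methylcarvone (C1–C6 enolate, carvone numbering) | CC(=C)[C@H]1CC=C(C)C([O-])=C1C.[Li+] | intermediate
7 | (5R,6S)-6-(1-hydroxyprop-2-en-1-yl)-2,6-dimethyl-5-(prop-1-en-2-yl)cyclohex-2-en-1-one, both carbinol epimers; hydroxyallyl group trans and methyl cis to isopropenyl | O=C1C(C)=CC[C@H](C(C)=C)[C@@]1(C)C(O)C=C | intermediate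
8 | (5R,6S)-2,6-dimethyl-6-(prop-2-enoyl)-5-(prop-1-en-2-yl)cyclohex-2-en-1-one; acryloyl trans to isopropenyl | O=C1C(C)=CC[C@H](C(C)=C)[C@@]1(C)C(=O)C=C | intermediate
9 | (4aR,8aS)-2,5,5,8a-tetramethyl-4a,5,6,7-tetrahydronaphthalene-1,8(4H,8aH)-dione; trans-fused, ketones at labdane C1 and C9, C7=C8 | O=C1C(C)=CC[C@@H]2C(C)(C)CCC(=O)[C@@]12C | intermediate
10 | potassium C1–C2 enolate of 9 | O=C1C(C)=CC[C@@H]2C(C)(C)CC=C([O-])[C@@]12C.[K+] | intermediate
11 | C1 enol triflate of 9 (1-triflyloxy-1,7-dien-9-one) | O=C1C(C)=CC[C@@H]2C(C)(C)CC=C(OS(=O)(=O)C(F)(F)F)[C@@]12C | intermediate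
12 | (4aR,8aR)-2,5,5,8a-tetramethyl-4a,5,6,8a-tetrahydronaphthalen-1(4H)-one (labdane C1=C2 and C7=C8, C9 ketone) | O=C1C(C)=CC[C@@H]2C(C)(C)CC=C[C@@]12C | intermediate
13 | (4aR,8aR)-2,5,5,8a-tetramethyl-4a,5,6,7,8,8a-hexahydronaphthalen-1(4H)-one (C7=C8, C9 ketone) | O=C1C(C)=CC[C@@H]2C(C)(C)CCC[C@@]12C | intermediate
14 | 2-(furan-3-yl)ethanol | OCCc1ccoc1 | starting material
15 | 3-(2-iodoethyl)furan | ICCc1ccoc1 | intermediate
16 | 2-(furan-3-yl)ethyllithium | [Li]CCc1ccoc1 | intermediate
17 | dichloro[2-(furan-3-yl)ethyl]cerium | Cl[Ce](Cl)CCc1ccoc1 | intermediate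
18 | 9-hydroxy-15,16-epoxy-ent-labda-7,13(16),14-triene, tertiary allylic alcohol; epimer from attack anti to C20 drawn | O[C@]1(CCc3ccoc3)C(C)=CC[C@@H]2C(C)(C)CCC[C@@]12C | intermediate
19 | 15,16-epoxy-ent-labda-8,13(16),14-trien-7-one | O=C1C[C@@H]2C(C)(C)CCC[C@@]2(C)C(CCc3ccoc3)=C1C | intermediate
20 | lithium C7–C8 enolate, C9–H set (chain cis to C20) | C(Cc1ccoc1)[C@@H]2C(C)=C([O-])C[C@@H]3C(C)(C)CCC[C@@]23C.[Li+] | intermediate
21 | C7 enol triflate, 7-triflyloxy-15,16-epoxy-ent-labda-7,13(16),14-triene | C(Cc1ccoc1)[C@@H]2C(C)=C(OS(=O)(=O)C(F)(F)F)C[C@@H]3C(C)(C)CCC[C@@]23C | intermediate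
22 | 15,16-epoxy-ent-labda-7,13(16),14-triene (3-substituted furan) | C(Cc1ccoc1)[C@@H]2C(C)=CC[C@@H]3C(C)(C)CCC[C@@]23C | intermediate
23 | furan 2,5-endoperoxide of 22 | C(CC1=CC4OOC1O4)[C@@H]2C(C)=CC[C@@H]3C(C)(C)CCC[C@@]23C | intermediate
24 | 16-hydroxy-ent-labda-7,13-dien-15,16-olide (4-substituted 5-hydroxyfuran-2(5H)-one, C16 epimers) | C(CC1=CC(=O)OC1O)[C@@H]2C(C)=CC[C@@H]3C(C)(C)CCC[C@@]23C | intermediate
25 | sodium (13Z)-16-hydroxy-ent-labda-7,13-dien-15-oate | OC/C(=C\C(=O)[O-])CC[C@@H]1C(C)=CC[C@@H]2C(C)(C)CCC[C@@]12C.[Na+] | intermediate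
26 | ent-labda-7,13-dien-15,16-olide (4-substituted furan-2(5H)-one) | C(CC1=CC(=O)OC1)[C@@H]2C(C)=CC[C@@H]3C(C)(C)CCC[C@@]23C | intermediate
27 | potassium (13Z)-16-hydroxy-ent-labda-7,13-dien-15-oate | OC/C(=C\C(=O)[O-])CC[C@@H]1C(C)=CC[C@@H]2C(C)(C)CCC[C@@]12C.[K+] | intermediate
28 | 2-(trimethylsilyl)ethoxymethyl (13Z)-16-hydroxy-ent-labda-7,13-dien-15-oate | OC/C(=C\C(=O)OCOCC[Si](C)(C)C)CC[C@@H]1C(C)=CC[C@@H]2C(C)(C)CCC[C@@]12C | intermediate
29 | 2-(trimethylsilyl)ethoxymethyl (13Z)-16-acetoxy-ent-labda-7,13-dien-15-oate | CC(=O)OC/C(=C\C(=O)OCOCC[Si](C)(C)C)CC[C@@H]1C(C)=CC[C@@H]2C(C)(C)CCC[C@@]12C | intermediate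
30 | 2-(trimethylsilyl)ethoxymethyl (13Z)-16-acetoxy-17-hydroxy-ent-labda-7,13-dien-15-oate | CC(=O)OC/C(=C\C(=O)OCOCC[Si](C)(C)C)CC[C@@H]1C(CO)=CC[C@@H]2C(C)(C)CCC[C@@]12C | intermediate
31 | (2Z)-3-(acetoxymethyl)-5-[(1S,4aR,8aR)-2-(hydroxymethyl)-5,5,8a-trimethyl-1,4,4a,5,6,7,8,8a-octahydronaphthalen-1-yl]pent-2-enoic acid | CC(=O)OC/C(=C\C(=O)O)CC[C@@H]1C(CO)=CC[C@@H]2C(C)(C)CCC[C@@]12C | target

**Step count**
Total: 17 steps. Longest linear sequence: 16 steps from (S)-carvone (steps 1–7 and 9–17); step 8 is a one-step side branch.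

**Steps most likely to fail**

Step 15. The Z-hydroxy ester may relactonise (or be alkylated on oxygen) during the alkylation stage, before the acetylating agent is added. The fallback sets out from 26 and never exposes a free hydroxyl next to an unprotected ester under basic conditions. The lactone is hydrolysed with KOH and the dry salt is silylated exhaustively (t-BuMe2SiCl, imidazole, DMF) to tert-butyldimethylsilyl (13Z)-16-(tert-butyldimethylsilyloxy)-ent-labda-7,13-dien-15-oate F1. K2CO3 in aqueous MeOH/THF cleaves only the silyl ester and gives (13Z)-16-(tert-butyldimethylsilyloxy)-ent-labda-7,13-dien-15-oic acid F2. SEMCl and i-Pr2NEt convert it into 2-(trimethylsilyl)ethoxymethyl (13Z)-16-(tert-butyldimethylsilyloxy)-ent-labda-7,13-dien-15-oate F3. The silyl ether is then removed with pyridine-buffered HF·pyridine in THF in the presence of Ac2O, so that the alcohol is acetylated as it is released. The route is rejoined at 29.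

Step 16. The allylic oxidation may lack site selectivity (C6 or C9 instead of C17) or run on to the enal. The fallback sets out from 29 and reaches the same alcohol by epoxide chemistry. Epoxidation with mCPBA/NaHCO3 should occur only at the electron-rich C7=C8 alkene, anti to C20, and give the 7,8-epoxide of 29 F4. Homolytic opening with Cp2TiCl (trivalent titanium, from Cp2TiCl2 and Mn in THF) at the tertiary C8, followed by loss of a C17 hydrogen, should give the exocyclic allylic alcohol 2-(trimethylsilyl)ethoxymethyl (13Z)-16-acetoxy-7-hydroxy-ent-labda-8(17),13-dien-15-oate F5. Ph3SiOReO3-catalysed 1,3-transposition then moves the hydroxyl to C17 and the alkene to the more substituted C7=C8 position. The route is rejoined at 30.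

Step 9. The primary organocerium reagent may fail to add to the C9 carbonyl, which is flanked by the quaternary C10 and the substituted C8, leaving enone or giving γ-deprotonation. The fallback sets out from 13 and uses a slim sp-hybridised nucleophile. Commercial furan-3-carbaldehyde is homologated (Ohira–Bestmann: dimethyl (1-diazo-2-oxopropyl)phosphonate, K2CO3, MeOH) to 3-ethynylfuran F6. Its lithium acetylide (n-BuLi, THF, −78 °C; CeCl3) is added to 13 to give the alkynyl carbinol 9-hydroxy-15,16-epoxy-ent-labda-7,13(16),14-trien-11-yne F7. Hydrogenation over RhCl(PPh3)3 saturates the alkyne and leaves the hindered C7=C8 alkene and the furan. The route is rejoined at 18.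

**Further compounds**
F1 | step 15 | tert-butyldimethylsilyl (13Z)-16-(tert-butyldimethylsilyloxy)-ent-labda-7,13-dien-15-oate | CC(C)(C)[Si](C)(C)OC/C(=C\C(=O)O[Si](C)(C)C(C)(C)C)CC[C@@H]1C(C)=CC[C@@H]2C(C)(C)CCC[C@@]12C
F2 | step 15 | (13Z)-16-(tert-butyldimethylsilyloxy)-ent-labda-7,13-dien-15-oic acid | CC(C)(C)[Si](C)(C)OC/C(=C\C(=O)O)CC[C@@H]1C(C)=CC[C@@H]2C(C)(C)CCC[C@@]12C
F3 | step 15 | 2-(trimethylsilyl)ethoxymethyl (13Z)-16-(tert-butyldimethylsilyloxy)-ent-labda-7,13-dien-15-oate | CC(C)(C)[Si](C)(C)OC/C(=C\C(=O)OCOCC[Si](C)(C)C)CC[C@@H]1C(C)=CC[C@@H]2C(C)(C)CCC[C@@]12C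
F4 | step 16 | 7,8-epoxide of 29 (oxygen anti to C20) | CC(=O)OC/C(=C\C(=O)OCOCC[Si](C)(C)C)CC[C@@H]1[C@@]3(C)O[C@H]3C[C@@H]2C(C)(C)CCC[C@@]12C
F5 | step 16 | 2-(trimethylsilyl)ethoxymethyl (13Z)-16-acetoxy-7-hydroxy-ent-labda-8(17),13-dien-15-oate | CC(=O)OC/C(=C\C(=O)OCOCC[Si](C)(C)C)CC[C@@H]1C(=C)[C@@H](O)C[C@@H]2C(C)(C)CCC[C@@]12C
F6 | step 9 | 3-ethynylfuran | C#Cc1ccoc1
F7 | step 9 | 9-hydroxy-15,16-epoxy-ent-labda-7,13(16),14-trien-11-yne | O[C@]1(C#Cc3ccoc3)C(C)=CC[C@@H]2C(C)(C)CCC[C@@]12C
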